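## Plan

- **Enabling feature (isoflavan numbering; ring D is the dimethylpyran on C2'–C3'):** C4 is a CH2 on C4a, ortho to C8a–O1 of ring A. O1=C8a–C4a=C4 is therefore a latent o-quinone methide, and C2=C3, with ring B on C3, is its two-atom partner.
- **Cuts:** the two O–Si bonds; C2–H back to a C2 acetal carrying a chiral alkoxy group; then C3–C4 and O1–C2 together ([4+2]). In the enol ether, C3–C1' (aryl–alkynyl coupling) and C2–O(auxiliary) are cut. In ring D, the O–CMe2 and C3'–vinyl bonds are cut (propargyl ether, Claisen cascade).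
- **Forward, the two halves:** ring D is closed first on 4-bromoresorcinol (ring B). The C2–C3 unit comes from trichloroethylene as an alkoxyacetylide, is joined to C1' and is semihydrogenated to the Z enol ether. Ring A is dressed separately as an O-Boc salicyl alcohol.
- **Forward, the union:** ring C closes last in the cycloaddition of the two halves. Acetal reduction and desilylation finish the synthesis.
- **Stereochemistry:** C3 (R), the only stereocentre, is set in the cycloaddition by the (1S,2R)-2-phenylcyclohexyl group on the oxygen of a geometrically pure Z enol ether. The transient C2 centre is erased afterwards.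

Key step: step 11

Assumption: the facial sense is assigned from the s-trans, C–H-eclipsed conformer of Z 2-phenylcyclohexyl enol ethers, in which the (1S,2R) group leaves the re,re face open and leads to 3R; both enantiomers of the alcohol are commercial, so the antipode would be used in steps 8 to 12 without other change if the correlation proved to be the reverse.

## Route

Step 1
Reactants: 1 2,4,6-trihydroxybenzaldehyde
Product: 2 2,6-dihydroxy-4-(triisopropylsilyloxy)benzaldehyde
Conditions: TIPSCl (1.05 equiv), imidazole, DMF, 0 °C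
Reagents that add atoms: chlorotriisopropylsilane, CC(C)[Si](Cl)(C(C)C)C(C)C
Why: Selective phenol silylation, in which the two ortho hydroxyls are held in hydrogen bonds to the formyl oxygen and flanked by it, so the bulky chlorosilane should take only the free and most acidic para hydroxyl.

Step 2
Reactants: 2 2,6-dihydroxy-4-(triisopropylsilyloxy)benzaldehyde
Product: 3 2-hydroxy-6-methoxy-4-(triisopropylsilyloxy)benzaldehyde
Conditions: MeOH (1.0 equiv), PPh3, DIAD, THF, 0 °C to rt
Reagents that add atoms: methanol, CO
Why: Mitsunobu etherification is neutral and so spares the base-sensitive para-silyloxy aldehyde, and it should stop after one of the two equivalent hydroxyls has reacted because the survivor is then locked in a strong hydrogen bond to the aldehyde and only one equivalent of reagents is offered.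

Step 3
Reactants: 3 2-hydroxy-6-methoxy-4-(triisopropylsilyloxy)benzaldehyde
Product: 4 tert-butyl 2-formyl-3-methoxy-5-(triisopropylsilyloxy)phenyl carbonate
Conditions: Boc2O, i-Pr2NEt, DMAP (cat), CH2Cl2, 0 °C to rt
Reagents that add atoms: di-tert-butyl dicarbonate, CC(C)(C)OC(=O)OC(=O)OC(C)(C)C
Why: DMAP-catalysed O-acylation with Boc2O is the standard way to aryl carbonates of salicylaldehydes, the acylpyridinium ion being reactive enough to overcome the hydrogen bond of the last phenol.

Step 4
Reactants: 4 tert-butyl 2-formyl-3-methoxy-5-(triisopropylsilyloxy)phenyl carbonate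
Product: 5 tert-butyl 2-(hydroxymethyl)-3-methoxy-5-(triisopropylsilyloxy)phenyl carbonate
Conditions: BH3·THF, THF, 0 °C; pH 7 buffer
Reagents that add atoms: none
Why: Borane reduction of the aldehyde runs through neutral alkoxyboranes and not through a free alkoxide, so the Boc group should stay on the phenol oxygen and the carbonate-transfer and elimination cascade, which a borohydride reduction would set off with over-reduction to the methyl arene, is not triggered.

Step 5
Reactants: 6 4-bromoresorcinol
Product: 7 2-bromo-5-(triisopropylsilyloxy)phenol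
Conditions: TIPSCl (1.0 equiv), imidazole, DMF, −10 °C
Reagents that add atoms: chlorotriisopropylsilane, CC(C)[Si](Cl)(C(C)C)C(C)C
Why: Sterically controlled monosilylation, in which the hydroxyl para to bromine is unhindered and the other is flanked by the halogen, so TIPSCl should mark the future 4'-OH and leave free the oxygen next to C1' that must become the pyran oxygen of ring D.

Step 6
Reactants: 7 2-bromo-5-(triisopropylsilyloxy)phenol; 8 3-chloro-3-methylbut-1-yne
Product: 9 [4-bromo-3-(2-methylbut-3-yn-2-yloxy)phenoxy]triisopropylsilane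
Conditions: CuCl2 (1 mol %), DBU, MeCN, 0 °C
Reagents that add atoms: none
Why: Copper-catalysed O-propargylation of a phenol with a tertiary propargylic chloride proceeds at 0 °C through a copper allenylidene-type electrophile, works well with acidic ortho-halophenols and avoids the prolonged heating with carbonate base that could loosen the aryl silyl ether.

Step 7
Reactants: 9 [4-bromo-3-(2-methylbut-3-yn-2-yloxy)phenoxy]triisopropylsilane
Product: 10 8-bromo-2,2-dimethyl-5-(triisopropylsilyloxy)-2H-chromene
Conditions: PhNEt2, 190 °C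
Reagents that add atoms: none
Why: Aromatic propargyl Claisen rearrangement followed by enolisation, 1,5-hydrogen shift and oxa-6π electrocyclisation is the classical route to 2,2-dimethyl-2H-chromenes, and because bromine blocks one ortho position the cascade can end only at the carbon between the two oxygens, which gives the 5-oxy-8-bromo pattern needed for rings B and D.

Step 8
Reactants: 11 (1S,2R)-2-phenylcyclohexan-1-ol; 12 trichloroethylene
Product: 14 (E)-1,2-dichlorovinyl (1S,2R)-2-phenylcyclohexyl ether, via dichloroacetylene 13 (not isolated)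
Conditions: KH, THF, 0 °C; then 12, −50 °C to rt
Reagents that add atoms: none
Why: The reaction of a potassium alkoxide with trichloroethylene is an elimination–addition in which loss of HCl gives 13 and the alkoxide adds to it in anti fashion to give the E dichloroenol ether, the two stereocentres of the auxiliary being untouched.

Step 9
Reactants: 14 (E)-1,2-dichlorovinyl (1S,2R)-2-phenylcyclohexyl ether; 10 8-bromo-2,2-dimethyl-5-(triisopropylsilyloxy)-2H-chromene
Product: 17 2,2-dimethyl-8-{[(1S,2R)-2-phenylcyclohexyl]oxyethynyl}-5-(triisopropylsilyloxy)-2H-chromene, via lithium alkoxyacetylide 15 (not isolated), via alkoxyethynylzinc chloride 16 (not isolated)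
Conditions: n-BuLi (2.2 equiv), THF, −78 to −40 °C; ZnCl2, −40 to 0 °C; 10, Pd(P(t-Bu)3)2 (5 mol %), THF, rt to 40 °C
Reagents that add atoms: none
Why: Two equivalents of n-BuLi turn 14 into 15 by dehydrochlorination and chlorine–lithium exchange, and after transmetalation to 16 a Negishi alkynylation with a bulky electron-rich phosphine should couple the electron-rich aryl bromide well below the temperature at which secondary alkyl ynol ethers fragment to ketenes.

Step 10
Reactants: 17 2,2-dimethyl-8-{[(1S,2R)-2-phenylcyclohexyl]oxyethynyl}-5-(triisopropylsilyloxy)-2H-chromene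
Product: 18 (Z)-2-[2,2-dimethyl-5-(triisopropylsilyloxy)-2H-chromen-8-yl]vinyl (1S,2R)-2-phenylcyclohexyl ether
Conditions: H2 (1 atm, one equivalent taken up), Pd/BaSO4, pyridine, rt
Reagents that add atoms: none
Why: Syn semihydrogenation of an alkoxyalkyne over poisoned palladium is the established stereospecific entry to Z enol ethers, needs no hot alkoxide that aryl silyl ethers would not survive, and should spare the chromene alkene, which is flanked by a quaternary carbon and binds to the poisoned surface far more slowly than the alkyne.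

Step 11
Reactants: 5 tert-butyl 2-(hydroxymethyl)-3-methoxy-5-(triisopropylsilyloxy)phenyl carbonate; 18 (Z)-2-[2,2-dimethyl-5-(triisopropylsilyloxy)-2H-chromen-8-yl]vinyl (1S,2R)-2-phenylcyclohexyl ether
Product: 20 (2R,3R)-3-[2,2-dimethyl-5-(triisopropylsilyloxy)-2H-chromen-8-yl]-5-methoxy-2-[(1S,2R)-2-phenylcyclohexyloxy]-7-(triisopropylsilyloxy)chroman, via o-quinone methide 19 (not isolated)
Conditions: t-BuMgCl (slow addition), Et2O, −78 °C to rt; 5 in 1.5-fold excess over 18
Reagents that add atoms: none
Why: t-BuMgCl, a base too hindered to add to a quinone methide, deprotonates the benzylic alcohol of 5, the magnesium alkoxide takes the Boc group over from the neighbouring phenol oxygen, and the phenoxide so freed expels tert-butyl carbonate from the benzylic carbon to give 19 well below room temperature. The electron-poor heterodiene O1=C8a–C4a=C4 of 19 and the electron-rich alkene of 18 then join in a concerted but asynchronous inverse-demand hetero-Diels–Alder reaction, the closest known cases being the low-temperature additions of quinone methides from O-Boc salicyl alcohols to 2-phenylcyclohexyl enol ethers and the additions of quinone methides to β-alkoxystyrenes that give 2-alkoxyisoflavans. Ring C closes in the [4+2] mode as a six-membered dihydropyran through the new C3–C4 and O1–C2 bonds, with rearomatisation of ring A as the driving force. Regiochemistry follows polarity, the methylene C4 meeting the nucleophilic β-carbon of the enol ether and O1 the alkoxy carbon, and the twist that the Z geometry forces on ring B keeps its donor oxygens from reversing this bias. C2 and C3 arise together by suprafacial addition, so the Z geometry fixes their cis relation whichever way the diene is oriented (C4 bears two hydrogens), while the absolute sense comes from the auxiliary: the Z substituent confines 18 to the s-trans C=C–O–C conformer with the carbinol C–H eclipsing the vinyl C–H, the phenyl group then covers the si face of the alkoxy carbon, and 19 adds to the re,re face to give 2R,3R. The step also needs chemoselectivity for the enol ether over the chromene alkene of 18 and over self-condensation of 19, which the far higher nucleophilicity of the enol ether, the two donor oxygens that tame 19 and its slow release in the presence of 18 should secure.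

Step 12
Reactants: 20 (2R,3R)-3-[2,2-dimethyl-5-(triisopropylsilyloxy)-2H-chromen-8-yl]-5-methoxy-2-[(1S,2R)-2-phenylcyclohexyloxy]-7-(triisopropylsilyloxy)chroman
Product: 21 (3R)-3-[2,2-dimethyl-5-(triisopropylsilyloxy)-2H-chromen-8-yl]-5-methoxy-7-(triisopropylsilyloxy)chroman
Conditions: Et3SiH, BF3·OEt2, CH2Cl2, −78 °C; aq NaHCO3
Reagents that add atoms: none
Why: In this ionic hydrogenation of a 2-alkoxychroman BF3 removes the exocyclic alkoxy group and Et3SiH should trap the cyclic oxocarbenium ion at C2 faster than C3 can lose its proton at −78 °C, so C2 becomes the methylene of the isoflavan, C3 keeps its R configuration, the auxiliary is recovered, and the aprotic cold medium leaves the chromene alkene and the aryl silyl ethers alone.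

Step 13
Reactants: 21 (3R)-3-[2,2-dimethyl-5-(triisopropylsilyloxy)-2H-chromen-8-yl]-5-methoxy-7-(triisopropylsilyloxy)chroman
Product: 22 (3R)-3-(5-hydroxy-2,2-dimethyl-2H-chromen-8-yl)-5-methoxychroman-7-ol
Conditions: Bu4NF, AcOH, THF, 0 °C
Reagents that add atoms: none
Why: Fluoride cleavage of aryl triisopropylsilyl ethers is fast at 0 °C, the AcOH buffer keeps the electron-rich phenols protonated, and nothing in the medium can affect C3, the methyl ether or the chromene.

## Compound list

1 | 2,4,6-trihydroxybenzaldehyde | O=Cc1c(O)cc(O)cc1O | starting material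
2 | 2,6-dihydroxy-4-(triisopropylsilyloxy)benzaldehyde | O=Cc1c(O)cc(O[Si](C(C)C)(C(C)C)C(C)C)cc1O | intermediate
3 | 2-hydroxy-6-methoxy-4-(triisopropylsilyloxy)benzaldehyde | COc1cc(O[Si](C(C)C)(C(C)C)C(C)C)cc(O)c1C=O | intermediate
4 | tert-butyl 2-formyl-3-methoxy-5-(triisopropylsilyloxy)phenyl carbonate | COc1cc(O[Si](C(C)C)(C(C)C)C(C)C)cc(OC(=O)OC(C)(C)C)c1C=O | intermediate
5 | tert-butyl 2-(hydroxymethyl)-3-methoxy-5-(triisopropylsilyloxy)phenyl carbonate | COc1cc(O[Si](C(C)C)(C(C)C)C(C)C)cc(OC(=O)OC(C)(C)C)c1CO | intermediate
6 | 4-bromoresorcinol | Oc1ccc(Br)c(O)c1 | starting material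
7 | 2-bromo-5-(triisopropylsilyloxy)phenol | Oc1cc(O[Si](C(C)C)(C(C)C)C(C)C)ccc1Br | intermediate
8 | 3-chloro-3-methylbut-1-yne | C#CC(C)(C)Cl | starting material
9 | [4-bromo-3-(2-methylbut-3-yn-2-yloxy)phenoxy]triisopropylsilane | C#CC(C)(C)Oc1cc(O[Si](C(C)C)(C(C)C)C(C)C)ccc1Br | intermediate
10 | 8-bromo-2,2-dimethyl-5-(triisopropylsilyloxy)-2H-chromene | CC1(C)C=Cc2c(O[Si](C(C)C)(C(C)C)C(C)C)ccc(Br)c2O1 | intermediate
11 | (1S,2R)-2-phenylcyclohexan-1-ol | O[C@H]1CCCC[C@@H]1c1ccccc1 | starting material
12 | trichloroethylene | ClC=C(Cl)Cl | starting material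
13 | dichloroacetylene (not isolated) | ClC#CCl | intermediate
14 | (E)-1,2-dichlorovinyl (1S,2R)-2-phenylcyclohexyl ether | Cl/C=C(/Cl)O[C@H]1CCCC[C@@H]1c1ccccc1 | intermediate
15 | lithium 2-[(1S,2R)-2-phenylcyclohexyloxy]ethynide (not isolated) | [Li]C#CO[C@H]1CCCC[C@@H]1c1ccccc1 | intermediate
16 | chloro{2-[(1S,2R)-2-phenylcyclohexyloxy]ethynyl}zinc (not isolated) | Cl[Zn]C#CO[C@H]1CCCC[C@@H]1c1ccccc1 | intermediate
17 | 2,2-dimethyl-8-{[(1S,2R)-2-phenylcyclohexyl]oxyethynyl}-5-(triisopropylsilyloxy)-2H-chromene | CC(C)[Si](C(C)C)(C(C)C)Oc1ccc(C#CO[C@H]2CCCC[C@@H]2c2ccccc2)c2c1C=CC(C)(C)O2 | intermediate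
18 | (Z)-2-[2,2-dimethyl-5-(triisopropylsilyloxy)-2H-chromen-8-yl]vinyl (1S,2R)-2-phenylcyclohexyl ether | CC(C)[Si](C(C)C)(C(C)C)Oc1ccc(/C=C\O[C@H]2CCCC[C@@H]2c2ccccc2)c2c1C=CC(C)(C)O2 | intermediate
19 | 5-methoxy-6-methylidene-3-(triisopropylsilyloxy)cyclohexa-2,4-dien-1-one (o-quinone methide, not isolated) | C=C1C(OC)=CC(O[Si](C(C)C)(C(C)C)C(C)C)=CC1=O | intermediate
20 | (2R,3R)-3-[2,2-dimethyl-5-(triisopropylsilyloxy)-2H-chromen-8-yl]-5-methoxy-2-[(1S,2R)-2-phenylcyclohexyloxy]-7-(triisopropylsilyloxy)chroman (2,3-cis acetal) | COc1cc(O[Si](C(C)C)(C(C)C)C(C)C)cc2c1C[C@H](c1ccc(O[Si](C(C)C)(C(C)C)C(C)C)c3c1OC(C)(C)C=C3)[C@H](O[C@H]1CCCC[C@@H]1c1ccccc1)O2 | intermediate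
21 | (3R)-3-[2,2-dimethyl-5-(triisopropylsilyloxy)-2H-chromen-8-yl]-5-methoxy-7-(triisopropylsilyloxy)chroman | COc1cc(O[Si](C(C)C)(C(C)C)C(C)C)cc2c1C[C@H](c1ccc(O[Si](C(C)C)(C(C)C)C(C)C)c3c1OC(C)(C)C=C3)CO2 | intermediate
22 | (3R)-3-(5-hydroxy-2,2-dimethyl-2H-chromen-8-yl)-5-methoxychroman-7-ol (CNP0320659.1) | COc1cc(O)cc2c1C[C@H](c1ccc(O)c3c1OC(C)(C)C=C3)CO2 | target

## Step count

Total steps: 13.
Longest linear sequence: 8 steps (5, 6, 7, 9, 10, 11, 12, 13). The ring A branch counts 7 steps and the auxiliary branch 6.

## Steps most likely to fail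

**1. Step 11.** The β-aryl enol ether is hindered and less nucleophilic than a simple vinyl ether. The cycloaddition may therefore lose the race against self-condensation of the quinone methide or its capture by tert-butoxide. Shielding of one alkene face by the auxiliary may also be incomplete.

The fallback gives up the cycloaddition for an Evans asymmetric alkylation followed by ether closure. It sets out from 18 and 5 and comes back to the route at 21. Mild hydrolysis of 18 (oxalic acid, wet THF, rt) gives arylacetaldehyde F1 and returns 11. Pinnick oxidation (NaClO2, NaH2PO4, 2-methylbut-2-ene, t-BuOH–H2O) gives arylacetic acid F2. This is joined to (R)-4-benzyloxazolidin-2-one (PivCl, Et3N, LiCl, THF) as N-acyloxazolidinone F3. An Appel reaction on 5 (CBr4, PPh3, CH2Cl2, −20 °C) gives benzylic bromide F4, which is used at once. Deprotonation of F3 with NaN(SiMe3)2 in THF at −78 °C and alkylation with F4 on the enolate face remote from the benzyl group forms C3–C4 and gives alkylated imide F5 with the R configuration. LiBH4 (THF, MeOH, 0 °C) releases primary alcohol F6. Piperidine in CH2Cl2 takes off the phenolic Boc group to give phenol alcohol F7. A Mitsunobu reaction (PPh3, DIAD, THF) then closes O1–C2 to give 21.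

**2. Step 12.** The Lewis acid may ionise the endocyclic C2–O1 bond, phenoxide being the better leaving group, and hydride capture would then open ring C. The oxocarbenium ion may also lose the C3 proton reversibly, which would erode the configuration. Adventitious acid may attack the chromene alkene.

The fallback replaces the ionic hydrogenation by hydrolysis, borohydride reduction and re-closure. It sets out from 20 and comes back at 21. Camphorsulfonic acid in wet MeCN at 0 °C cleaves the acetal to lactol F8 with recovery of 11. NaBH4 in EtOH is added without delay, so that the open hydroxy aldehyde form is reduced before it can enolise, and this gives phenol alcohol F7. The Mitsunobu closure described above then leads to 21.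

**3. Step 9.** Oxidative addition of the electron-rich aryl bromide may be slow. The ynol ether may decompose under the influence of zinc salts or warming, and the acetylide may homocouple.

The fallback moves the coupling from the alkyne to a preformed Z alkene, which also makes the semihydrogenation of step 10 unnecessary. It sets out from 14 and 10 and comes back at 18. Treatment of 14 with n-BuLi (2.2 equiv, THF, −78 to −40 °C) and a methanol quench gives terminal ynol ether F9. Radical hydrostannation (Bu3SnH, AIBN, benzene, 60 °C) adds in anti fashion to give (Z)-2-alkoxyvinylstannane F10. A Stille coupling with 10 (Pd(PPh3)4, CuI, toluene–DMF, 80 °C, no fluoride additive so that the silyl ether survives) proceeds with retention of geometry to give 18.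

## Further compounds

F1 | step 11 | 2-[2,2-dimethyl-5-(triisopropylsilyloxy)-2H-chromen-8-yl]acetaldehyde | O=CCc1ccc(O[Si](C(C)C)(C(C)C)C(C)C)c2c1OC(C)(C)C=C2
F2 | step 11 | 2-[2,2-dimethyl-5-(triisopropylsilyloxy)-2H-chromen-8-yl]acetic acid | OC(=O)Cc1ccc(O[Si](C(C)C)(C(C)C)C(C)C)c2c1OC(C)(C)C=C2
F3 | step 11 | (R)-4-benzyl-3-{2-[2,2-dimethyl-5-(triisopropylsilyloxy)-2H-chromen-8-yl]acetyl}oxazolidin-2-one | O=C(Cc1ccc(O[Si](C(C)C)(C(C)C)C(C)C)c2c1OC(C)(C)C=C2)N1[C@H](Cc2ccccc2)COC1=O
F4 | step 11 | 2-(bromomethyl)-3-methoxy-5-(triisopropylsilyloxy)phenyl tert-butyl carbonate | COc1cc(O[Si](C(C)C)(C(C)C)C(C)C)cc(OC(=O)OC(C)(C)C)c1CBr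
F5 | step 11 | (R)-4-benzyl-3-{(2R)-3-[2-(tert-butoxycarbonyloxy)-6-methoxy-4-(triisopropylsilyloxy)phenyl]-2-[2,2-dimethyl-5-(triisopropylsilyloxy)-2H-chromen-8-yl]propanoyl}oxazolidin-2-one | COc1cc(O[Si](C(C)C)(C(C)C)C(C)C)cc(OC(=O)OC(C)(C)C)c1C[C@H](c1ccc(O[Si](C(C)C)(C(C)C)C(C)C)c2c1OC(C)(C)C=C2)C(=O)N1[C@H](Cc2ccccc2)COC1=O
F6 | step 11 | tert-butyl 2-{(2R)-2-[2,2-dimethyl-5-(triisopropylsilyloxy)-2H-chromen-8-yl]-3-hydroxypropyl}-3-methoxy-5-(triisopropylsilyloxy)phenyl carbonate | COc1cc(O[Si](C(C)C)(C(C)C)C(C)C)cc(OC(=O)OC(C)(C)C)c1C[C@H](c1ccc(O[Si](C(C)C)(C(C)C)C(C)C)c2c1OC(C)(C)C=C2)CO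
F7 | step 11 | 2-{(2R)-2-[2,2-dimethyl-5-(triisopropylsilyloxy)-2H-chromen-8-yl]-3-hydroxypropyl}-3-methoxy-5-(triisopropylsilyloxy)phenol | COc1cc(O[Si](C(C)C)(C(C)C)C(C)C)cc(O)c1C[C@H](c1ccc(O[Si](C(C)C)(C(C)C)C(C)C)c2c1OC(C)(C)C=C2)CO
F8 | step 12 | (3R)-3-[2,2-dimethyl-5-(triisopropylsilyloxy)-2H-chromen-8-yl]-5-methoxy-7-(triisopropylsilyloxy)chroman-2-ol (anomeric mixture) | COc1cc(O[Si](C(C)C)(C(C)C)C(C)C)cc2c1C[C@H](c1ccc(O[Si](C(C)C)(C(C)C)C(C)C)c3c1OC(C)(C)C=C3)C(O)O2
F9 | step 9 | ethynyl (1S,2R)-2-phenylcyclohexyl ether | C#CO[C@H]1CCCC[C@@H]1c1ccccc1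
F10 | step 9 | tributyl{(Z)-2-[(1S,2R)-2-phenylcyclohexyloxy]vinyl}stannane | CCCC[Sn](CCCC)(CCCC)/C=C\O[C@H]1CCCC[C@@H]1c1ccccc1
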